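Locants follow ent-kaurane numbering throughout (C1–C5 and C10 are ring A, C20 is the methyl on C10, C9 is the ketone on C10, C15/C16 are the two-carbon bridge from C8 to C13). The route is a paper proposal; nothing in it has been run or modelled.

## Analysis of the target

Compound 39 is an 8,9-seco-ent-kaurane. Ring A, a cyclohexane (C1–C5, C10), is trans-fused through C5–C10 to a ten-membered carbocycle (C5–C6–C7–C8–C14–C13–C12–C11–C9–C10). The C15–C16 unit bridges C8 and C13, so C8=C14 is both an E-alkene of the large ring and the alkene of a 5-methylenecyclopent-2-enone (ring D). There are six stereocentres, (1S,3S,5R,7R,10S,13R). In ring A the C10 methyl and H5 are trans-diaxial, the C1 hydroxyl is equatorial and cis to that methyl, and the C3 acetate is axial and trans to it, so the two oxygens are 1,3-anti. C7 (allylic carbinol) and C13 sit across the macrocycle with no direct stereochemical link to ring A. The sensitive groups are the cross-conjugated exo-methylene enone (a Michael acceptor), the β-hydroxy ketone C1–C10–C9 with its quaternary α-carbon (retro-aldol in base), the acetate next to a free hydroxyl, and the C9 ketone, whose C11 methylene competes in any enolate step. The difficulties are the strained bridged ten-membered ring, the quaternary C10 flanked by a ketone and a carbinol, and the relay of configuration from C7/C13 to C5/C10. The strategy rests on the C5–C10 bond. C10 is α and C5 is β to the C9 ketone, the trans relation of C9 and C6 is the geometry of an E-enone, and the oxygens at C1 and C3 are what a 1-alkoxy-3-silyloxydiene leaves behind, so ring A can be annulated last by a [4+2] addition to C10=C5.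

## Retrosynthetic reasoning

39 ⇒ 38 ⇒ 35 ⇒ 34. The exo-methylene enone and the free C7 hydroxyl are unveiled last: the O–Si bond, the C16=C17 bond (Mannich methylenation) and the C15 ketal are cut in that order. Keeping C15 as a ketal up to 34 means that no enolate, copper–boryl, hydride or samarium step meets a second enone.

34 ⇒ 33 ⇒ 31. The C1 hydroxyl is cis to the axial C10 methyl. A nucleophile adding to C1 of a ring A enone such as 28 would enter anti to that methyl and give the wrong epimer, so the C1 oxygen cannot come from conjugate addition at C1. It is made instead from a C1 ketone by delivering hydride on the face of the C3 oxygen. An Evans–Tishchenko reduction of β-hydroxy ketone 33 gives this 1,3-anti pattern and places the acetyl group on O3 in the same operation. 33 comes from enone 31 by conjugate borylation–oxidation, where axial attack at C3 gives the axial oxygen.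

31 ⇒ 30 ⇒ 29 ⇒ 28. The cycloaddition necessarily puts the ring A carbonyl at C3, while the plan above needs it at C1. The carbonyl is therefore transposed by epoxidation, Wharton transposition and oxidation. This costs three steps and buys a predictable configuration at both C1 and C3.

28 ⇒ 25. The C4–CH3 bond is cut. A diene with two terminal substituents would not reach the s-cis conformation, so the second methyl is added afterwards through the cross-conjugated enolate. The C11 methylene of the C9 ketone is the more accessible acidic site, so the C9 ketone is first masked in the flask as its silyl enol ether (26).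

25 ⇒ 21 + 23. This is the key disconnection: C1–C10 and C4–C5 are cut. It removes ring A, the quaternary centre and two stereocentres in one step and leaves bicycle 21 with only C7 and C13. The forward reaction has to add diene 23 to one face of a trisubstituted E-enone held in a ten-membered ring.

21 ⇒ 20 ⇒ 19. The C9–C10 bond is cut (Nozaki–Hiyama–Kishi closure). It joins an aldehyde to an sp2 carbon whose alkenyl iodide geometry is retained, and the carbinol formed is oxidised at once, so the ring closure creates no lasting stereocentre. Closure at C7–C8 would have set C7 in the cyclisation.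

19 ⇒ 18 ⇒ 17 ⇒ 16 ⇒ 15 ⇒ 14 ⇒ 11 + 3. The C7–C8 bond is cut: the alkenyl metal from iodo ketal 11 adds to aldehyde 3. C13 is too remote to control C7, so C7 is set by oxidation to 15 and catalyst-controlled reduction to 16.

11 ⇒ 10 ⇒ 9 ⇒ 8 ⇒ 4 + 5. The C12–C13 bond is cut: conjugate addition trans to the silyloxy group of 4 sets C13. The silyloxy group then serves as the leaving group that regenerates the enone (9), which is iodinated at C8 and ketalised.

3 ⇒ 2 ⇒ 1, and 23 ⇒ 22. The E-alkenyl iodide comes from syn-hydrozirconation and iodination of alkynol 1. The diene comes from enolisation and silylation of enone 22.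

## Alternatives that were turned down

Alternative 1: The cyclopentenone is disconnected at C13–C14, C15–C16 and C8–C15 as a [2+2+1] of an alkyne (C8≡C14), a terminal alkene (C13=C16) and a carbonyl ligand. C14 is tied to C9 through a temporary tertiary carbinol so that the substrate is a 1,6-enyne. The forward key step is a cobalt-mediated Pauson–Khand reaction giving the bicyclo[3.3.0]octenone A1. The C9–C14 bond is cut later by a Grob fragmentation that opens the ten-membered ring and leaves the C9 ketone. In its favour, cyclocarbonylation of 1,6-enynes is among the most dependable ring constructions, C13 is set by the tether, and the strained ring is revealed by fragmentation and not closed by cyclisation. On ring formation and on stereocontrol it is stronger than the chosen route, because it does not depend on the conformation of a macrocycle. Against it, ring A with four stereocentres and four different protecting groups has to be built first in a long linear sequence. After A1 the C7–C8 bond must still be made, a leaving group must be placed antiperiplanar to C9–C14, and the fragmentation must deliver the E geometry of C8=C14. The chosen route offers convergence instead: it reaches its key step with two stereocentres and adds ring A in one operation.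

Alternative 2: The C11–C12 bond is disconnected as a [3,3] shift within an eight-membered cyclic enol ether (exocyclic methylene C11 on C9, ring oxygen on C14, exocyclic methylene C12 on C13), made by Tebbe methylenation of a lactone. The forward key step is a thermal Claisen ring expansion that forms C11–C12, breaks C14–O and gives the ten-membered C9 ketone A2. In its favour, the expansion is driven by carbonyl formation, needs no high dilution and tolerates ring strain. As a way to make the ten-membered ring it is more secure than the chromium-mediated closure used here. Against it, A2 carries its alkene at C13=C14 and a hydrogen at C8. The alkene has to be moved to C8=C14, and C13, which is sp2 in A2, has to be re-created by an uncontrolled protonation γ to the C15 carbonyl. The C8 centre set in the rearrangement is erased, and ring A must already be complete before a lactone is methylenated twice. The chosen route fixes C13 from the first step and never has to repair the position of the ring D alkene.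

Alternative 3: The C8–C14 bond is disconnected as an Ireland–Claisen rearrangement of the silyl ketene acetal of a twelve-membered lactone (ester carbon C15, allylic oxygen on C16, exocyclic methylene C14 on C13). The forward key step forms C8–C14, breaks C16–O and contracts the lactone to the ten-membered carbocyclic acid A3. In its favour, lactonisation to a twelve-membered ring is far easier than any direct closure of a ten-membered carbocycle, so on macrocyclisation it is the strongest of all four plans. Against it, A3 has no ring D: the C15–C16 bond, the C8=C14 unsaturation and the C13 stereocentre all remain to be made. C9 is still at the alcohol level, the ketene acetal geometry and the chair or boat preference inside a macrolactone are hard to predict, and four orthogonal protecting groups are carried. It is the longest plan. The chosen route has ring D in place from the start and spends its late steps only on ring A.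

Key step: step 16

Remark: 14 and 20 are mixtures at the carbinol carbon that is oxidised in the next step; 24–26 are carried as C4 epimers (and C1 epimers for 24) with the endo-derived isomer drawn; 29 and 30 are drawn with the C1 oxygen anti to the C10 methyl; none of these centres survives.

## Steps

Step 1
Reactants: 1 pent-3-yn-1-ol
Product: 2 (E)-4-iodopent-3-en-1-ol
Conditions: Cp2Zr(H)Cl (2.5 equiv), THF, 0 °C to rt; then I2, 0 °C
Reagents that add atoms: iodine, II
Why: Hydrozirconation is a syn addition; with excess reagent the alkenylzirconium should equilibrate to the isomer with zirconium on the methyl-bearing carbon, remote from the alkoxide chain. Iodinolysis goes with retention, so iodine ends trans to the chain (E).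

Step 2
Reactants: 2 (E)-4-iodopent-3-en-1-ol
Product: 3 (E)-4-iodopent-3-enal
Conditions: DMP, NaHCO3, CH2Cl2, 0 °C; used at once without chromatography
Reagents that add atoms: none
Why: Buffered Dess–Martin oxidation is neutral enough to give the β,γ-unsaturated aldehyde without moving the double bond into conjugation.

Step 3
Reactants: 4 (S)-4-(tert-butyldimethylsilyloxy)cyclopent-2-en-1-one; 5 1-[(3-bromopropoxy)methyl]-4-methoxybenzene
Product: 8 (3S,4S)-4-(tert-butyldimethylsilyloxy)-3-{3-[(4-methoxybenzyl)oxy]propyl}cyclopentan-1-one, via Grignard reagent 6 (not isolated), via silyl enol ether 7 (not isolated)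
Conditions: 5, Mg, THF, rt; then 4, CuBr·SMe2 (10 mol%), TMSCl (2 equiv), THF, −78 °C; 1 M HCl, 0 °C, brief
Reagents that add atoms: none
Why: Copper-catalysed conjugate addition of the Grignard reagent occurs anti to the C4 silyloxy group of 4, the usual trans selectivity of 4-oxygenated cyclopentenones, and this fixes the future C13. Trapping as the silyl enol ether prevents enolate equilibration and early loss of the silyloxy group.

Step 4
Reactants: 8 (3S,4S)-4-(tert-butyldimethylsilyloxy)-3-{3-[(4-methoxybenzyl)oxy]propyl}cyclopentan-1-one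
Product: 9 (S)-4-{3-[(4-methoxybenzyl)oxy]propyl}cyclopent-2-en-1-one
Conditions: DBU (1.2 equiv), CH2Cl2, 0 °C, 30 min
Reagents that add atoms: none
Why: E1cB loss of the β-silyloxy group gives the 4-substituted enone. Short exposure at 0 °C should avoid γ-deprotonation, which would racemise the stereocentre.

Step 5
Reactants: 9 (S)-4-{3-[(4-methoxybenzyl)oxy]propyl}cyclopent-2-en-1-one
Product: 10 (S)-2-iodo-4-{3-[(4-methoxybenzyl)oxy]propyl}cyclopent-2-en-1-one
Conditions: I2 (1.5 equiv), pyridine/CH2Cl2 (1:1), 0 °C to rt
Reagents that add atoms: iodine, II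
Why: α-Iodination of enones by I2/pyridine (conjugate addition of pyridine, iodination of the enolate, elimination) is reliable for cyclopentenones and leaves the PMB ether alone.

Step 6
Reactants: 10 (S)-2-iodo-4-{3-[(4-methoxybenzyl)oxy]propyl}cyclopent-2-en-1-one
Product: 11 (S)-6-iodo-8-{3-[(4-methoxybenzyl)oxy]propyl}-1,4-dioxaspiro[4.4]non-6-ene
Conditions: 1,2-bis(trimethylsilyloxy)ethane (2 equiv), TMSOTf (5 mol%), CH2Cl2, −78 to −20 °C
Reagents that add atoms: 1,2-bis(trimethylsilyloxy)ethane, C[Si](C)(C)OCCO[Si](C)(C)C
Why: Silyl-transfer ketalisation runs cold, so the double bond should not migrate and the γ-stereocentre should not epimerise. The ketal masks C15 for the rest of the route and makes the C8–I bond a clean source of an alkenyllithium.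

Step 7
Reactants: 11 (S)-6-iodo-8-{3-[(4-methoxybenzyl)oxy]propyl}-1,4-dioxaspiro[4.4]non-6-ene; 3 (E)-4-iodopent-3-enal
Product: 14 (3E)-4-iodo-1-[(8S)-8-{3-[(4-methoxybenzyl)oxy]propyl}-1,4-dioxaspiro[4.4]non-6-en-6-yl]pent-3-en-1-ol (both carbinol epimers), via alkenyllithium 12 (not isolated), via organocerium reagent 13 (not isolated)
Conditions: t-BuLi (2.1 equiv), THF, −78 °C; CeCl3 (1.2 equiv), −78 °C; then 3 (1.3 equiv), −78 °C
Reagents that add atoms: none
Why: Iodine–lithium exchange gives the 2-lithio allylic ketal; the less basic organocerium reagent then adds 1,2 to the enolisable aldehyde and forms C7–C8. C13 is too far away to induce, so both C7 epimers are taken on.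

Step 8
Reactants: 14 (3E)-4-iodo-1-[(8S)-8-{3-[(4-methoxybenzyl)oxy]propyl}-1,4-dioxaspiro[4.4]non-6-en-6-yl]pent-3-en-1-ol
Product: 15 (3E)-4-iodo-1-[(8S)-8-{3-[(4-methoxybenzyl)oxy]propyl}-1,4-dioxaspiro[4.4]non-6-en-6-yl]pent-3-en-1-one
Conditions: DMP, NaHCO3, CH2Cl2, 0 °C
Reagents that add atoms: none
Why: Dess–Martin oxidation converges both epimers on the enone; the buffered, neutral medium keeps the skipped C5=C10 alkene out of conjugation.

Step 9
Reactants: 15 (3E)-4-iodo-1-[(8S)-8-{3-[(4-methoxybenzyl)oxy]propyl}-1,4-dioxaspiro[4.4]non-6-en-6-yl]pent-3-en-1-one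
Product: 16 (1R,3E)-4-iodo-1-[(8S)-8-{3-[(4-methoxybenzyl)oxy]propyl}-1,4-dioxaspiro[4.4]non-6-en-6-yl]pent-3-en-1-ol
Conditions: (S)-Me-CBS oxazaborolidine [(S)-1-methyl-3,3-diphenylhexahydropyrrolo[1,2-c][1,3,2]oxazaborole] (0.5 equiv), catecholborane (2 equiv), toluene, −78 °C
Reagents that add atoms: none
Why: Corey–Bakshi–Shibata reduction: the α-branched alkenyl group (C8) acts as the large substituent and the C6 methylene as the small one, so the (S)-catalyst should give the (R)-carbinol at C7, the same sense as acetophenone to (R)-1-phenylethanol. Catecholborane at −78 °C does not hydroborate the alkenes.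

Step 10
Reactants: 16 (1R,3E)-4-iodo-1-[(8S)-8-{3-[(4-methoxybenzyl)oxy]propyl}-1,4-dioxaspiro[4.4]non-6-en-6-yl]pent-3-en-1-ol
Product: 17 tert-butyldimethylsilyl ether of 16
Conditions: TBSCl, imidazole, DMF, rt
Reagents that add atoms: tert-butyldimethylsilyl chloride, CC(C)(C)[Si](C)(C)Cl
Why: Standard silylation of a secondary allylic alcohol; the basic conditions do not endanger the ketal.

Step 11
Reactants: 17 tert-butyldimethylsilyl ether of 16
Product: 18 3-[(8S)-6-[(1R,3E)-1-(tert-butyldimethylsilyloxy)-4-iodopent-3-en-1-yl]-1,4-dioxaspiro[4.4]non-6-en-8-yl]propan-1-ol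
Conditions: DDQ (1.3 equiv), CH2Cl2/pH 7 phosphate buffer (10:1), 0 °C
Reagents that add atoms: none
Why: Oxidative cleavage of the PMB ether by DDQ is orthogonal to the silyl ether, the alkenyl iodide and, when buffered, the ketal.

Step 12
Reactants: 18 3-[(8S)-6-[(1R,3E)-1-(tert-butyldimethylsilyloxy)-4-iodopent-3-en-1-yl]-1,4-dioxaspiro[4.4]non-6-en-8-yl]propan-1-ol
Product: 19 3-[(8S)-6-[(1R,3E)-1-(tert-butyldimethylsilyloxy)-4-iodopent-3-en-1-yl]-1,4-dioxaspiro[4.4]non-6-en-8-yl]propanal
Conditions: DMP, NaHCO3, CH2Cl2, 0 °C to rt
Reagents that add atoms: none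
Why: Dess–Martin oxidation of a primary alcohol to the aldehyde, neutral towards all other groups present.

Step 13
Reactants: 19 3-[(8S)-6-[(1R,3E)-1-(tert-butyldimethylsilyloxy)-4-iodopent-3-en-1-yl]-1,4-dioxaspiro[4.4]non-6-en-8-yl]propanal
Product: 20 bridged bicyclic allylic alcohol (C9 carbinol both epimers; (E)-C10=C5; 7R; 13S; C7 OTBS; C15 dioxolane)
Conditions: CrCl2 (10 equiv), NiCl2 (0.1 equiv), DMSO/THF, 0.003 M, rt
Reagents that add atoms: none
Why: Nozaki–Hiyama–Kishi reaction: zerovalent nickel inserts into the C–I bond and transmetalates to trivalent chromium, and the alkenylchromium adds only to the aldehyde, with retention of the E geometry, to form C9–C10. The cyclopentene holds the two chains 1,3 to each other, which should help closure of the ten-membered ring at high dilution.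

Step 14
Reactants: 20 bridged bicyclic allylic alcohol
Product: 21 bridged bicyclic (E)-enone (C9 ketone; (E)-C10=C5 with 10-methyl; C8=C14; 7R; 13S; C7 OTBS; C15 dioxolane)
Conditions: DMP, NaHCO3, CH2Cl2, 0 °C, in the dark; stored cold
Reagents that add atoms: none
Why: Oxidation of the allylic alcohol gives the E-enone without touching the alkene geometry. 21 is a strained 1,5-diene and is kept cold to avoid Cope rearrangement and E/Z isomerisation.

Step 15
Reactants: 22 (E)-1-methoxypent-1-en-3-one
Product: 23 (1E,3Z)-1-methoxy-3-(trimethylsilyloxy)penta-1,3-diene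
Conditions: TMSOTf (1.1 equiv), Et3N (1.3 equiv), Et2O, 0 °C; distilled
Reagents that add atoms: trimethylsilyl trifluoromethanesulfonate, C[Si](C)(C)OS(=O)(=O)C(F)(F)F
Why: Soft enolisation of the ethyl ketone gives the silyl enol ether with the methyl group on the outside of the diene (3Z), the only geometry that still reaches the s-cis conformation.

Step 16
Reactants: 21 bridged bicyclic (E)-enone; 23 (1E,3Z)-1-methoxy-3-(trimethylsilyloxy)penta-1,3-diene
Product: 25 tricyclic ring A enone (4R,5R,7R,10R,13S; C1=C2–C3 enone; one C4 methyl; C9 ketone; C7 OTBS; C15 dioxolane), via cycloadduct 24 (not isolated)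
Conditions: 23 (3 equiv), Et2AlCl (1.2 equiv), CH2Cl2, −78 to −30 °C; then TFA, CH2Cl2, 0 °C
Reagents that add atoms: none
Why: The aluminium Lewis acid binds the C9 carbonyl and the diene adds in a concerted but asynchronous [4+2] cycloaddition, its nucleophilic C4 terminus leading at the β-carbon C5 and C1 closing on the α-carbon C10. The closest known reaction type is the cycloaddition of 1-alkoxy-3-silyloxydienes with α-substituted enones to form quaternary ring-fusion carbons, combined with the outer-face addition chemistry of medium-ring E-alkenes. Ring A is closed by intermolecular [4+2] annulation, with both σ-bonds (C1–C10, C4–C5) formed suprafacially on the alkene. C10 and C5 are created together: the E geometry of the dienophile fixes their relative configuration (C9 trans to C6, methyl trans to H5), and the π-face attacked fixes their absolute sense. That face is controlled by the macrocycle, since an E-alkene in a ten-membered ring turns one face to the ring interior and the diene can reach only the outer face; the required (5R,10R) product needs the conformer whose fold matches the natural skeleton to be the one that reacts, which modelling must confirm. C1 (methoxy) and C4 (methyl) depend on endo or exo approach and are not needed, because TFA removes the silyl group and methanol to give the enone and step 17 makes C4 quaternary. Chemoselectivity is secured by the C15 ketal, which leaves the E-enone as the only activated alkene, and regioselectivity by the polarity of the diene. The strain of the E-enone should offset its trisubstitution, and the low temperature avoids Cope rearrangement of the 1,5-diene.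

Step 17
Reactants: 25 tricyclic ring A enone
Product: 28 4,4-dimethyl ring A enone (5R,7R,10R,13S; C1=C2–C3 enone; C9 ketone), via enol silane 26 (not isolated), via methylated enol silane 27 (not isolated)
Conditions: TMSCl (1.05 equiv) then LiN(i-Pr)2 (1.05 equiv), THF, −78 °C; LiN(i-Pr)2 (1.5 equiv), −78 to −30 °C; MeI (5 equiv), DMPU, −78 to 0 °C; 10% aq citric acid, THF, 0 °C
Reagents that add atoms: iodomethane, CI
Why: The first equivalent of amide base should remove the unhindered C11 methylene proton in preference to the C4 methine, which is syn-axial to the C10 methyl, and the enolate is trapped at once as the C9 silyl enol ether. The second equivalent can then only form the cross-conjugated C3–C4 enolate, whose methylation makes C4 quaternary. Mild acid returns the C9 ketone.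

Step 18
Reactants: 28 4,4-dimethyl ring A enone
Product: 29 1,2-epoxy-3-ketone (epoxide anti to the C10 methyl)
Conditions: t-BuOOH (3 equiv), DBU (1.5 equiv), CH2Cl2, 0 °C to rt
Reagents that add atoms: tert-butyl hydroperoxide, CC(C)(C)OO
Why: Nucleophilic (Weitz–Scheffer) epoxidation of the enone by the hydroperoxide anion; the non-aqueous base spares the C9 ketone. The epoxide configuration is of no consequence, since C1 and C2 lose it in steps 19 and 20.

Step 19
Reactants: 29 1,2-epoxy-3-ketone
Product: 30 ring A 2-en-1-ol (C2=C3; C1 carbinol)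
Conditions: N2H4·H2O (5 equiv), AcOH (1 equiv), MeOH, 0 °C to rt
Reagents that add atoms: none
Why: Wharton transposition: the hydrazone of the C3 ketone fragments with loss of N2 and opens the epoxide to the C2=C3 alkene and the C1 carbinol. The hindered ten-membered C9 ketone should condense much more slowly.

Step 20
Reactants: 30 ring A 2-en-1-ol
Product: 31 ring A 2-en-1-one (C1 ketone; C2=C3; 4,4-dimethyl; C9 ketone)
Conditions: DMP, NaHCO3, CH2Cl2, 0 °C
Reagents that add atoms: none
Why: Dess–Martin oxidation of the allylic alcohol completes the 1,3-carbonyl transposition. Neutral conditions are chosen because C1 and C9 now form a non-enolisable 1,3-diketone that nucleophilic base could cleave.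

Step 21
Reactants: 31 ring A 2-en-1-one
Product: 33 β-hydroxy ketone (C3 hydroxyl axial and trans to the C10 methyl; C1 ketone), via boronate 32 (not isolated)
Conditions: B2pin2 (1.3 equiv), CuCl (10 mol%), NaOt-Bu (10 mol%), bis[2-(diphenylphosphino)phenyl] ether (10 mol%), MeOH (2 equiv), THF, 0 °C to rt; then 30% H2O2, pH 7 phosphate buffer, 0 °C
Reagents that add atoms: hydrogen peroxide, OO
Why: Copper-catalysed conjugate borylation: the boryl-copper species should add to C3 axially, anti to the pseudoaxial methyl on C4 and on the face opposite the C10 methyl. Buffered peroxide then oxidises the C–B bond with retention to the axial C3 hydroxyl.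

Step 22
Reactants: 33 β-hydroxy ketone
Product: 34 ring A 3-acetate 1-ol (C3 OAc axial; C1 OH equatorial and cis to the C10 methyl; C7 OTBS; C15 dioxolane)
Conditions: CH3CHO (8 equiv), SmI2 (0.3 equiv), THF, −10 °C
Reagents that add atoms: acetaldehyde, CC=O
Why: Evans–Tishchenko reduction: the hemiacetal of the C3 hydroxyl with acetaldehyde, bound to trivalent samarium, transfers hydride to C1 through a six-membered transition state on the face of the C3 oxygen. This sets the 1,3-anti C1 carbinol and leaves the acetyl group on O3 in the same step. The C9 ketone has no β-hydroxyl at the outset and sits in a hindered medium ring.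

Step 23
Reactants: 34 ring A 3-acetate 1-ol
Product: 35 C15 enone (cyclopent-2-enone with C16 methylene unsubstituted; C7 OTBS)
Conditions: PPTS, THF/H2O (5:1), 45 °C
Reagents that add atoms: water, O
Why: The allylic dioxolane hydrolyses under mild acid that the secondary silyl ether and the acetate should withstand.

Step 24
Reactants: 35 C15 enone
Product: 38 7-O-tert-butyldimethylsilyl ether of the target, via Mannich base 36 (not isolated), via ammonium iodide 37 (not isolated)
Conditions: LiN(SiMe3)2 (2.3 equiv), THF, −78 °C; Me2N=CH2+ I− (3 equiv), −78 to 0 °C; MeI, CH2Cl2, rt; aq NaHCO3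
Reagents that add atoms: dimethylmethyleneammonium iodide, C=[N+](C)C.[I-]
Why: Mannich methylenation: after the C1 alkoxide forms, kinetic deprotonation should take the cyclopentenone α′-methylene C16, which enolises far faster than C11 of the ten-membered ketone, and the enolate adds to the iminium salt. Quaternisation and mild base then eliminate trimethylamine to give the exo-methylene enone.

Step 25
Reactants: 38 7-O-tert-butyldimethylsilyl ether of the target
Product: 39 target, (1S,3S,5R,7R,10S,13R)-3-acetoxy-1,7-dihydroxy-8,9-seco-ent-kaura-8(14),16-diene-9,15-dione (CNP0223751.1)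
Conditions: HF·pyridine, THF, 0 °C to rt
Reagents that add atoms: none
Why: Acidic fluoride removes the silyl ether without the basic conditions that would threaten the exo-methylene enone, the acetate or the β-hydroxy ketone.

## Compound list

1 | pent-3-yn-1-ol | CC#CCCO | starting material
2 | (E)-4-iodopent-3-en-1-ol | OCC/C=C(\C)I | intermediate
3 | (E)-4-iodopent-3-enal | O=CC/C=C(\C)I | intermediate
4 | (S)-4-(tert-butyldimethylsilyloxy)cyclopent-2-en-1-one | O=C1C=C[C@@H](O[Si](C)(C)C(C)(C)C)C1 | starting material
5 | 1-[(3-bromopropoxy)methyl]-4-methoxybenzene | COc1ccc(COCCCBr)cc1 | starting material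
6 | {3-[(4-methoxybenzyl)oxy]propyl}magnesium bromide | COc1ccc(COCCC[Mg]Br)cc1 | intermediate (not isolated)
7 | trimethylsilyl enol ether of 8 | C[Si](C)(C)OC1=C[C@H](CCCOCc2ccc(OC)cc2)[C@@H](O[Si](C)(C)C(C)(C)C)C1 | intermediate (not isolated)
8 | (3S,4S)-4-(tert-butyldimethylsilyloxy)-3-{3-[(4-methoxybenzyl)oxy]propyl}cyclopentan-1-one | O=C1C[C@H](CCCOCc2ccc(OC)cc2)[C@@H](O[Si](C)(C)C(C)(C)C)C1 | intermediate
9 | (S)-4-{3-[(4-methoxybenzyl)oxy]propyl}cyclopent-2-en-1-one | O=C1C=C[C@@H](CCCOCc2ccc(OC)cc2)C1 | intermediate
10 | (S)-2-iodo-4-{3-[(4-methoxybenzyl)oxy]propyl}cyclopent-2-en-1-one | O=C1C(I)=C[C@@H](CCCOCc2ccc(OC)cc2)C1 | intermediate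
11 | (S)-6-iodo-8-{3-[(4-methoxybenzyl)oxy]propyl}-1,4-dioxaspiro[4.4]non-6-ene | C1C2(OCCO2)C(I)=C[C@H]1CCCOCc1ccc(OC)cc1 | intermediate
12 | 6-lithio analogue of 11 | C1C2(OCCO2)C([Li])=C[C@H]1CCCOCc1ccc(OC)cc1 | intermediate (not isolated)
13 | 6-(dichlorocerio) analogue of 11 | C1C2(OCCO2)C([Ce](Cl)Cl)=C[C@H]1CCCOCc1ccc(OC)cc1 | intermediate (not isolated)
14 | (3E)-4-iodo-1-[(8S)-8-{3-[(4-methoxybenzyl)oxy]propyl}-1,4-dioxaspiro[4.4]non-6-en-6-yl]pent-3-en-1-ol, both carbinol epimers | C1C2(OCCO2)C(C(O)C/C=C(\C)I)=C[C@H]1CCCOCc1ccc(OC)cc1 | intermediate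
15 | (3E)-4-iodo-1-[(8S)-8-{3-[(4-methoxybenzyl)oxy]propyl}-1,4-dioxaspiro[4.4]non-6-en-6-yl]pent-3-en-1-one | C1C2(OCCO2)C(C(=O)C/C=C(\C)I)=C[C@H]1CCCOCc1ccc(OC)cc1 | intermediate
16 | (1R,3E)-4-iodo-1-[(8S)-8-{3-[(4-methoxybenzyl)oxy]propyl}-1,4-dioxaspiro[4.4]non-6-en-6-yl]pent-3-en-1-ol | C1C2(OCCO2)C([C@H](O)C/C=C(\C)I)=C[C@H]1CCCOCc1ccc(OC)cc1 | intermediate
17 | tert-butyldimethylsilyl ether of 16 | C1C2(OCCO2)C([C@H](O[Si](C)(C)C(C)(C)C)C/C=C(\C)I)=C[C@H]1CCCOCc1ccc(OC)cc1 | intermediate
18 | 3-[(8S)-6-[(1R,3E)-1-(tert-butyldimethylsilyloxy)-4-iodopent-3-en-1-yl]-1,4-dioxaspiro[4.4]non-6-en-8-yl]propan-1-ol | C1C2(OCCO2)C([C@H](O[Si](C)(C)C(C)(C)C)C/C=C(\C)I)=C[C@H]1CCCO | intermediate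
19 | 3-[(8S)-6-[(1R,3E)-1-(tert-butyldimethylsilyloxy)-4-iodopent-3-en-1-yl]-1,4-dioxaspiro[4.4]non-6-en-8-yl]propanal | C1C2(OCCO2)C([C@H](O[Si](C)(C)C(C)(C)C)C/C=C(\C)I)=C[C@H]1CCC=O | intermediate
20 | bridged bicyclic allylic alcohol: ten-membered ring C5–C6–C7–C8–C14–C13–C12–C11–C9–C10 bridged by C15–C16; C9 carbinol (both epimers); (E)-C10=C5 with 10-methyl; C8=C14; (7R)-OTBS; (13S); C15 ethylene ketal | C1C3(OCCO3)C2=C[C@H]1CCC(O)/C(C)=C/C[C@H]2O[Si](C)(C)C(C)(C)C | intermediate
21 | bridged bicyclic (E)-enone: as 20 with C9 ketone; (7R,13S) | C1C3(OCCO3)C2=C[C@H]1CCC(=O)/C(C)=C/C[C@H]2O[Si](C)(C)C(C)(C)C | intermediate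
22 | (E)-1-methoxypent-1-en-3-one | CCC(=O)/C=C/OC | starting material
23 | (1E,3Z)-1-methoxy-3-(trimethylsilyloxy)penta-1,3-diene | CO/C=C/C(O[Si](C)(C)C)=C/C | intermediate
24 | primary cycloadduct: ring A with C1 methoxy, C2=C3 trimethylsilyl enol ether, C4 methyl (endo isomer drawn) | C1C3(OCCO3)C2=C[C@H]1CCC(=O)[C@@]1(C)[C@H](C[C@H]2O[Si](C)(C)C(C)(C)C)[C@@H](C)C(O[Si](C)(C)C)=C[C@H]1OC | intermediate (not isolated)
25 | tricyclic ring A enone, (4R,5R,7R,10R,13S): C1=C2–C3 enone, one C4 methyl, C9 ketone, C7 OTBS, C15 ethylene ketal | C1C3(OCCO3)C2=C[C@H]1CCC(=O)[C@@]1(C)[C@H](C[C@H]2O[Si](C)(C)C(C)(C)C)[C@@H](C)C(=O)C=C1 | intermediate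
26 | C9 trimethylsilyl enol ether (C9=C11) of 25 | C1C3(OCCO3)C2=C[C@H]1CC=C(O[Si](C)(C)C)[C@@]1(C)[C@H](C[C@H]2O[Si](C)(C)C(C)(C)C)[C@@H](C)C(=O)C=C1 | intermediate (not isolated)
27 | C9 trimethylsilyl enol ether (C9=C11) of 28 | C1C3(OCCO3)C2=C[C@H]1CC=C(O[Si](C)(C)C)[C@@]1(C)[C@H](C[C@H]2O[Si](C)(C)C(C)(C)C)C(C)(C)C(=O)C=C1 | intermediate (not isolated)
28 | 4,4-dimethyl ring A enone, (5R,7R,10R,13S): C1=C2–C3 enone, C9 ketone, C7 OTBS, C15 ethylene ketal | C1C3(OCCO3)C2=C[C@H]1CCC(=O)[C@@]1(C)[C@H](C[C@H]2O[Si](C)(C)C(C)(C)C)C(C)(C)C(=O)C=C1 | intermediate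
29 | 1,2-epoxy-3-ketone of 28, epoxide on the face opposite the C10 methyl; other centres as in 28 | C1C3(OCCO3)C2=C[C@H]1CCC(=O)[C@@]1(C)[C@H](C[C@H]2O[Si](C)(C)C(C)(C)C)C(C)(C)C(=O)[C@H]2O[C@@H]12 | intermediate
30 | ring A 2-en-1-ol: C2=C3, C1 hydroxyl trans to the C10 methyl; other centres as in 28 | C1C3(OCCO3)C2=C[C@H]1CCC(=O)[C@@]1(C)[C@H](C[C@H]2O[Si](C)(C)C(C)(C)C)C(C)(C)C=C[C@H]1O | intermediate
31 | ring A 2-en-1-one: C1 ketone, C2=C3, 4,4-dimethyl, C9 ketone; other centres as in 28 | C1C3(OCCO3)C2=C[C@H]1CCC(=O)[C@@]1(C)[C@H](C[C@H]2O[Si](C)(C)C(C)(C)C)C(C)(C)C=CC1=O | intermediate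
32 | 3-(pinacolatoboryl)-1-ketone: boron on C3 trans to the C10 methyl | C1C3(OCCO3)C2=C[C@H]1CCC(=O)[C@@]1(C)[C@H](C[C@H]2O[Si](C)(C)C(C)(C)C)C(C)(C)[C@@H](B4OC(C)(C)C(C)(C)O4)CC1=O | intermediate (not isolated)
33 | β-hydroxy ketone: C3 hydroxyl axial, trans to the C10 methyl; C1 ketone | C1C3(OCCO3)C2=C[C@H]1CCC(=O)[C@@]1(C)[C@H](C[C@H]2O[Si](C)(C)C(C)(C)C)C(C)(C)[C@@H](O)CC1=O | intermediate
34 | ring A 3-acetate 1-ol: C3 OAc axial, C1 OH equatorial and cis to the C10 methyl; C7 OTBS; C15 ethylene ketal | C1C3(OCCO3)C2=C[C@H]1CCC(=O)[C@@]1(C)[C@H](C[C@H]2O[Si](C)(C)C(C)(C)C)C(C)(C)[C@@H](OC(C)=O)C[C@@H]1O | intermediate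
35 | C15 enone: 34 with the ketal hydrolysed (cyclopent-2-enone, C16 methylene unsubstituted) | C1C(=O)C2=C[C@H]1CCC(=O)[C@@]1(C)[C@H](C[C@H]2O[Si](C)(C)C(C)(C)C)C(C)(C)[C@@H](OC(C)=O)C[C@@H]1O | intermediate
36 | Mannich base: 35 with CH2NMe2 on C16 (C16 epimers) | CN(C)CC1C(=O)C2=C[C@H]1CCC(=O)[C@@]1(C)[C@H](C[C@H]2O[Si](C)(C)C(C)(C)C)C(C)(C)[C@@H](OC(C)=O)C[C@@H]1O | intermediate (not isolated)
37 | trimethylammonium iodide of 36 | C[N+](C)(C)CC1C(=O)C2=C[C@H]1CCC(=O)[C@@]1(C)[C@H](C[C@H]2O[Si](C)(C)C(C)(C)C)C(C)(C)[C@@H](OC(C)=O)C[C@@H]1O.[I-] | intermediate (not isolated)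
38 | 7-O-tert-butyldimethylsilyl ether of the target | C=C1C(=O)C2=C[C@H]1CCC(=O)[C@@]1(C)[C@H](C[C@H]2O[Si](C)(C)C(C)(C)C)C(C)(C)[C@@H](OC(C)=O)C[C@@H]1O | intermediate
39 | (1S,3S,5R,7R,10S,13R)-3-acetoxy-1,7-dihydroxy-8,9-seco-ent-kaura-8(14),16-diene-9,15-dione (CNP0223751.1) | C=C1C(=O)C2=C[C@H]1CCC(=O)[C@@]1(C)[C@H](C[C@H]2O)C(C)(C)[C@@H](OC(C)=O)C[C@@H]1O | target

## Step count and least certain steps

Total: 25 steps. Longest linear sequence: 22 steps (from 4 through steps 3–14 and 16–25). The aldehyde branch (steps 1, 2) joins at step 7 and the diene branch (step 15) at step 16.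

Step 16 (key step). The most likely failure is poor or reversed facial selectivity, if the ring-flipped conformer of the ten-membered E-enone is the one that reacts. Slow cycloaddition at the trisubstituted alkene would also give time for the diene to decompose, for the Lewis acid to ionise the allylic ketal, or for the 1,5-diene to undergo Cope rearrangement on warming. The fallback delivers the diene intramolecularly from the C7 oxygen. In 25 the C5–C4 bond and the C7–O bond lie on the same side across C6, so a short silicon bridge should favour the required face. Starting from 21, HF·pyridine removes the silyl group to give the C7 alcohol of the bicyclic enone F1. i-Pr2Si(OTf)2 and 2,6-lutidine, then 22 and Et3N, attach the dienol ether through a diisopropylsilylene bridge to give the tethered triene F2. Intramolecular cycloaddition (toluene, 40 °C) gives the bridged silyl bis-ether cycloadduct F3. TFA/H2O and then HF·pyridine release the C7-hydroxy ring A enone F4, and TBSCl/imidazole returns to 25.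

Step 13. The bridged ten-membered ring with two E-alkenes is strained, so ring closure may be slower than intermolecular coupling or reduction of the alkenyl-chromium species, leading to oligomers or to the de-iodinated aldehyde. The fallback closes the same bond at the ketone oxidation level with a more reactive carbanion. Starting from 18, oxidation with TEMPO/PhI(OAc)2 gives the carboxylic acid F5, and coupling with MeNHOMe·HCl (EDC) gives the N-methoxy-N-methylamide F6. Iodine–lithium exchange (t-BuLi, THF, −78 °C, high dilution) followed by intramolecular acylation (Parham-type cyclisation) gives enone 21 directly, bypassing 19 and 20.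

Step 17. The first deprotonation may not be fully selective for C11. Any enolisation at C4 first is trapped as the dienol silane, and the second equivalent of base then leads to methylation at C11. The fallback removes the C9 carbonyl during the alkylation. Starting from 25, i-Bu2AlH (CH2Cl2, −78 °C) reduces both ketones to the C3,C9-diol F7. MnO2 reoxidises only the allylic C3 alcohol to give the enone C9-alcohol F8. LiN(i-Pr)2 (2.5 equiv) and MeI can then only form and methylate the C3–C4 enolate, giving the 4,4-dimethyl enone C9-alcohol F9, and Dess–Martin oxidation of the C9 carbinol returns 28.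

Step 22. Hydride transfer to the hindered C1 ketone may be slow. The new C1 hydroxyl could then direct a second Tishchenko reduction of the C9 ketone, or the acetyl group could migrate. The fallback separates reduction and acylation. Starting from 33, Evans–Saksena reduction (Me4NBH(OAc)3, AcOH/MeCN, −20 °C) gives the 1,3-anti diol F10. Ac2O/DMAP gives the 1,3-diacetate F11, and K2CO3/MeOH at 0 °C should cleave the more accessible equatorial C1 acetate first to return 34.

## Further compounds

F1 | step 16 | C7 alcohol of the bicyclic enone (21 without the silyl group) | C1C3(OCCO3)C2=C[C@H]1CCC(=O)/C(C)=C/C[C@H]2O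
F2 | step 16 | tethered triene: C7–O–Si(i-Pr)2–O bridge to C3 of the (1E,3Z)-1-methoxypenta-1,3-dien-3-yl unit | C1C3(OCCO3)C2=C[C@H]1CCC(=O)/C(C)=C/C[C@H]2O[Si](C(C)C)(C(C)C)OC(\C=C\OC)=C/C
F3 | step 16 | bridged silyl bis-ether cycloadduct (C1 and C4 epimers) | C1C3(OCCO3)C2=C[C@H]1CCC(=O)[C@@]1(C)[C@H](C[C@H]2O[Si](C(C)C)(C(C)C)O4)C(C)C4=CC1OC
F4 | step 16 | C7-hydroxy ring A enone (25 without the silyl group, C4 epimers) | C1C3(OCCO3)C2=C[C@H]1CCC(=O)[C@@]1(C)[C@H](C[C@H]2O)C(C)C(=O)C=C1
F5 | step 13 | carboxylic acid from 18 | C1C2(OCCO2)C([C@H](O[Si](C)(C)C(C)(C)C)C/C=C(\C)I)=C[C@H]1CCC(=O)O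
F6 | step 13 | N-methoxy-N-methylamide of F5 | C1C2(OCCO2)C([C@H](O[Si](C)(C)C(C)(C)C)C/C=C(\C)I)=C[C@H]1CCC(=O)N(C)OC
F7 | step 17 | C3,C9-diol from 25 (carbinol epimers) | C1C3(OCCO3)C2=C[C@H]1CCC(O)[C@@]1(C)[C@H](C[C@H]2O[Si](C)(C)C(C)(C)C)[C@@H](C)C(O)C=C1
F8 | step 17 | ring A enone with C9 carbinol | C1C3(OCCO3)C2=C[C@H]1CCC(O)[C@@]1(C)[C@H](C[C@H]2O[Si](C)(C)C(C)(C)C)[C@@H](C)C(=O)C=C1
F9 | step 17 | 4,4-dimethyl ring A enone with C9 carbinol | C1C3(OCCO3)C2=C[C@H]1CCC(O)[C@@]1(C)[C@H](C[C@H]2O[Si](C)(C)C(C)(C)C)C(C)(C)C(=O)C=C1
F10 | step 22 | 1,3-anti diol (C1 OH equatorial, C3 OH axial) | C1C3(OCCO3)C2=C[C@H]1CCC(=O)[C@@]1(C)[C@H](C[C@H]2O[Si](C)(C)C(C)(C)C)C(C)(C)[C@@H](O)C[C@@H]1O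
F11 | step 22 | 1,3-diacetate of F10 | C1C3(OCCO3)C2=C[C@H]1CCC(=O)[C@@]1(C)[C@H](C[C@H]2O[Si](C)(C)C(C)(C)C)C(C)(C)[C@@H](OC(C)=O)C[C@@H]1OC(C)=O
A1 | alternative 1 | bicyclo[3.3.0]oct-1-en-3-one carrying ring A on C9 (C9 OTES, C1 OTBS, C3 OPMB, C7 dimethyl acetal) | O=C1C=C2[C@H](C1)CC[C@@]2(O[Si](CC)(CC)CC)[C@@]3(C)[C@H](CC(OC)OC)C(C)(C)[C@@H](OCc4ccc(OC)cc4)C[C@@H]3O[Si](C)(C)C(C)(C)C
A2 | alternative 2 | bridged ten-membered C9 ketone with C13=C14 alkene and C8–H (C7 OTBS, C15 dioxolane, C1 OTBS, C3 OPMB) | C1C3(OCCO3)[C@@H]2C=C1CCC(=O)[C@@]1(C)[C@H](C[C@H]2O[Si](C)(C)C(C)(C)C)C(C)(C)[C@@H](OCc4ccc(OC)cc4)C[C@@H]1O[Si](C)(C)C(C)(C)C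
A3 | alternative 3 | ten-membered carbocyclic acid with exocyclic methylene on C13 (C15 acid on C8, C7 OTBS, C9 OTES, C1 OTBS, C3 OPMB) | C=C1C[C@H](C(=O)O)[C@H](O[Si](C)(C)C(C)(C)C)C[C@@H]2C(C)(C)[C@@H](OCc3ccc(OC)cc3)C[C@H](O[Si](C)(C)C(C)(C)C)[C@@]2(C)[C@H](O[Si](CC)(CC)CC)CC1
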